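**Retrosynthetic overview**
- Last bond: the C8–CH2 bond of the prenyl group. It is made by C-alkylation at the only free arene carbon of 6-benzoyl-5,7-dihydroxy-2,2-dimethyl-2H-chromene.
- Key disconnection: the 2H-pyran (C4–C4a, O1–C2) and the benzene ring (C5–C6) are cut together, giving prenal and 4-hydroxy-6-phenacyl-2-pyrone. The pyrone is a sacrificial template that fixes O1 para to the benzoyl group.
- The phenacylpyrone comes from triacetic acid lactone and methyl benzoate by dianion acylation.
- Ring order: the phenyl and pyrone rings are bought. In one flask the 2H-pyran closes (oxa-6π), the pyrone opens and the benzene ring closes (Claisen). No ring is formed after that.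

Assumption: the target has no stereocentre and no stereogenic double bond, so it is achiral and there is no enantiomer to select. The route makes the one compound the SMILES describes.

**Step 1**
Reactants: 1 4-hydroxy-6-methyl-2H-pyran-2-one (triacetic acid lactone); 2 methyl benzoate
Product: 3 4-hydroxy-6-(2-oxo-2-phenylethyl)-2H-pyran-2-one
Conditions: LDA (3.1 equiv, commercial solution), THF/DMPU, −78 → 0 °C; then 2 (1.0 equiv), −78 °C → rt; 2 M HCl
Reagents that add atoms: none
Why: Crossed Claisen-type acylation of the lactone dianion, in which the vinylogous 6-methyl group is the next most acidic site after the 4-OH, its carbanion attacks the non-enolisable ester, the third equivalent of base stores the more acidic product as its enolate so no second addition occurs, and no stereocentre is formed.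

**Step 2**
Reactants: 3 4-hydroxy-6-(2-oxo-2-phenylethyl)-2H-pyran-2-one; 4 3-methylbut-2-enal (prenal)
Product: 8 (5,7-dihydroxy-2,2-dimethyl-2H-chromen-6-yl)(phenyl)methanone, via oxatriene 5 (not isolated), via pyranopyranone 6 (not isolated), via pyran ester 7 (not isolated)
Conditions: 4 (1.05 equiv), ethylenediammonium diacetate (10 mol %), MeOH, 50 °C; then, same flask, Mg(OMe)2 (4 equiv, commercial MeOH solution), reflux; 1 M HCl
Reagents that add atoms: none
Why: Proposed new method: amine-catalysed Knoevenagel condensation of prenal at pyrone C3 (pKa about 5, far more reactive in the buffer than the phenacyl CH2) gives oxatriene 5, which closes by oxa-6π electrocyclisation onto the C4 oxygen to 6 (the known formal [3+3] annulation of 4-hydroxy-2-pyrones with enals), then methoxide opens the lactone to the Mg-chelated β-diketone ester 7, whose ester α-carbon is fully substituted so the competing aldol mode is blocked and only Claisen/Dieckmann C-acylation by the diketone carbon followed by enolisation to the phenol remains (closest known reaction: the Mg(OMe)2 conversion of 6-(2-oxoalkyl)-4-hydroxy-2-pyrones and 3,5,7-trioxo esters into acylphloroglucinols), excess Mg(OMe)2 also removes the water from the first stage, the pyran oxygen ends up para to the benzoyl group, and no stereocentre is formed.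

**Step 3**
Reactants: 8 (5,7-dihydroxy-2,2-dimethyl-2H-chromen-6-yl)(phenyl)methanone; 9 1-bromo-3-methylbut-2-ene (prenyl bromide)
Product: 10 (5,7-dihydroxy-2,2-dimethyl-8-(3-methylbut-2-en-1-yl)-2H-chromen-6-yl)(phenyl)methanone
Conditions: 9 (1.1 equiv), KOH (1.1 equiv), MeOH/H2O, 0 °C → rt
Reagents that add atoms: none
Why: C-alkylation of an ambident acylphloroglucinol-type phenoxide (SN2 at the primary allylic bromide), in which C8 is the only unsubstituted ring carbon and lies ortho/para to three oxygen donors, the protic medium hydrogen-bonds the phenoxide oxygens and favours attack through carbon, rearomatisation leaves the linear prenyl group, the chromene alkene and the ketone are inert to cold dilute base, and no stereocentre is formed.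

**Compound list**
1 | 4-hydroxy-6-methyl-2H-pyran-2-one (triacetic acid lactone) | CC1=CC(O)=CC(=O)O1 | starting material
2 | methyl benzoate | COC(=O)c1ccccc1 | starting material
3 | 4-hydroxy-6-(2-oxo-2-phenylethyl)-2H-pyran-2-one | O=C(CC1=CC(O)=CC(=O)O1)c1ccccc1 | intermediate
4 | 3-methylbut-2-enal (prenal) | CC(C)=CC=O | starting material
5 | (3E)-3-(3-methylbut-2-en-1-ylidene)-6-(2-oxo-2-phenylethyl)-2H-pyran-2,4(3H)-dione (butenylidene chain cis to the C4 ketone) | CC(C)=C/C=C1\C(=O)C=C(CC(=O)c2ccccc2)OC1=O | intermediate
6 | 2,2-dimethyl-7-(2-oxo-2-phenylethyl)-2H,5H-pyrano[4,3-b]pyran-5-one | CC1(C)C=CC2=C(O1)C=C(CC(=O)c1ccccc1)OC2=O | intermediate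
7 | methyl 6-(2,4-dioxo-4-phenylbutyl)-2,2-dimethyl-2H-pyran-5-carboxylate | COC(=O)C1=C(CC(=O)CC(=O)c2ccccc2)OC(C)(C)C=C1 | intermediate
8 | (5,7-dihydroxy-2,2-dimethyl-2H-chromen-6-yl)(phenyl)methanone | CC1(C)C=Cc2c(O1)cc(O)c(C(=O)c1ccccc1)c2O | intermediate
9 | 1-bromo-3-methylbut-2-ene (prenyl bromide) | CC(C)=CCBr | starting material
10 | (5,7-dihydroxy-2,2-dimethyl-8-(3-methylbut-2-en-1-yl)-2H-chromen-6-yl)(phenyl)methanone | CC(C)=CCc1c(O)c(C(=O)c2ccccc2)c(O)c2c1OC(C)(C)C=C2 | target

**Total step count:** 3. **Longest linear sequence:** 3.

**Steps most likely to fail**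

Step 2 carries the highest risk. The phenacyl CH2 may compete in the Knoevenagel stage, or the anionic pyranopyranone may open only sluggishly. The fallback sets out from 1 and comes back at 6. It inverts the order of C–C bond formation so that the aldehyde never meets a phenacyl methylene. Compound 1 is condensed with 4 under the same amine catalysis to give 2,2,7-trimethyl-2H,5H-pyrano[4,3-b]pyran-5-one F1. The 7-methyl group of F1 is deprotonated as a vinylogous ester enolate (LiHMDS, 2.2 equiv, THF, −78 °C) and benzoylated with 2. This gives 6 as an isolated compound, so the methoxide-triggered lactone-to-phenol switch to 8 can be optimised on pure material.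

Step 3 may suffer from O-prenylation and from a second alkylation at C8 with dearomatisation. The fallback sets out from 8 and comes back at 10. It replaces the phenoxide alkylation by a cross-coupling. NIS in MeCN at 0 °C iodinates the only free arene position to give (5,7-dihydroxy-8-iodo-2,2-dimethyl-2H-chromen-6-yl)(phenyl)methanone F2. Stille coupling of F2 with commercial tributyl(3-methylbut-2-enyl)stannane (Pd2(dba)3, AsPh3, DMF, 70 °C) then forms the C8–CH2 bond with linear selectivity and gives 10.

Step 1 may fail through poor solubility of the dilithiated pyrone or proton transfer from the product. The fallback sets out from 2 and comes back at 3. It assembles the chain in open form and lactonises last. The dianion of acetylacetone (NaH, then n-BuLi, THF, 0 °C) is acylated with 2 to give 1-phenylhexane-1,3,5-trione F3. The trianion of F3 (LDA, 3.2 equiv) is carboxylated at the terminal methyl group with CO2 to give 3,5,7-trioxo-7-phenylheptanoic acid F4. Cold acetic anhydride cyclodehydrates F4 to 3.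

**Further compounds**
F1 | step 2 | 2,2,7-trimethyl-2H,5H-pyrano[4,3-b]pyran-5-one | CC1=CC2=C(C=CC(C)(C)O2)C(=O)O1
F2 | step 3 | (5,7-dihydroxy-8-iodo-2,2-dimethyl-2H-chromen-6-yl)(phenyl)methanone | CC1(C)C=Cc2c(O1)c(I)c(O)c(C(=O)c1ccccc1)c2O
F3 | step 1 | 1-phenylhexane-1,3,5-trione | CC(=O)CC(=O)CC(=O)c1ccccc1
F4 | step 1 | 3,5,7-trioxo-7-phenylheptanoic acid | OC(=O)CC(=O)CC(=O)CC(=O)c1ccccc1
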